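**Retrosynthetic overview**
1. Last ring: the 3(2H)-furanone with its C3–O–C10 bridge, by transannular gold-catalysed carbonyl-to-alkyne cyclization with 1,2-shift of a methyl group (C1→C10) in a ten-membered 1-hydroxy-1-methyl-2-yn-10-one.
2. Ten-membered carbocycle and α-methylene-γ-lactone together: intramolecular indium Barbier allylation (C6–C7) of a (Z)-enynal carrying a 2-(bromomethyl)enoate, then lactonization.
3. C8–C9: reagent-controlled syn boron aldol of an α-acetoxy ketone with a bromo enal; the C9 acetate is already in place and the new C8 hydroxyl is isovalerylated.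
4. α-Acetoxy ketone from (Z)-3-methylpent-2-en-4-yn-1-ol, methyl pyruvate (asymmetric alkynylation sets C1), ICH2Cl and acetate; bromo enal from dimethoxyacetaldehyde and methyl acrylate.
5. Ring order: lactone and carbocycle in one step, then the furanone.

Assumption: germacrane numbering (ring C1–C10, lactone C11–C13, methyls C14 and C15) is used for locants, and for each chiral controller (amino-alcohol ligand in step 2, Ipc2BOTf in step 7) the enantiomer is the one that gives the stated face selectivity.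

**Route**

Step 1
Reactants: 1 (2Z)-3-methylpent-2-en-4-yn-1-ol
Product: 2 triethyl{[(2Z)-3-methylpent-2-en-4-yn-1-yl]oxy}silane
Conditions: Et3SiCl, imidazole, CH2Cl2, 0 °C
Reagents that add atoms: chlorotriethylsilane CC[Si](Cl)(CC)CC
Why: Standard silyl ether protection of the primary allylic alcohol, which masks O6 until it is converted directly to the aldehyde in step 9.

Step 2
Reactants: 2 triethyl{[(2Z)-3-methylpent-2-en-4-yn-1-yl]oxy}silane; 3 methyl pyruvate
Product: 4 methyl (2R,5Z)-2-hydroxy-2,5-dimethyl-7-[(triethylsilyl)oxy]hept-5-en-3-ynoate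
Conditions: Zn(OTf)2 (20 mol %), threo-3-[(tert-butyldimethylsilyl)oxy]-2-(dimethylamino)-1-(4-nitrophenyl)propan-1-ol (22 mol %; whichever enantiomer gives the 2R product), Et3N (30 mol %), toluene, 60 °C
Reagents that add atoms: none
Why: Catalytic enantioselective zinc acetylide addition to an α-keto ester (asymmetric alkynylation), in which the chiral zinc amino-alkoxide delivers the alkynyl group to the Re face of the ketone and so sets the 2R tertiary carbinol (future C1) that later controls C10.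

Step 3
Reactants: 4 methyl (2R,5Z)-2-hydroxy-2,5-dimethyl-7-[(triethylsilyl)oxy]hept-5-en-3-ynoate; 5 chloroiodomethane
Product: 6 (3R,6Z)-1-chloro-3-hydroxy-3,6-dimethyl-8-[(triethylsilyl)oxy]oct-6-en-4-yn-2-one
Conditions: 5 (3 equiv), MeLi·LiBr (4 equiv), THF, −78 °C; sat. aq NH4Cl
Reagents that add atoms: none
Why: Ester homologation with chloromethyllithium made in situ (carbenoid acylation), where the stable tetrahedral lithium adduct prevents over-addition, the tertiary alcohol is carried as its lithium alkoxide and the stereocentre is untouched.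

Step 4
Reactants: 6 (3R,6Z)-1-chloro-3-hydroxy-3,6-dimethyl-8-[(triethylsilyl)oxy]oct-6-en-4-yn-2-one
Product: 7 (3R,6Z)-3-hydroxy-3,6-dimethyl-2-oxo-8-[(triethylsilyl)oxy]oct-6-en-4-yn-1-yl acetate
Conditions: CsOAc, DMF, 0 to 23 °C
Reagents that add atoms: cesium acetate CC(=O)[O-].[Cs+]
Why: SN2 displacement of the activated α-keto chloride by acetate installs the C9 oxygen directly as the acetate of the target and gives the glycolate-type ketone for the aldol.

Step 5
Reactants: 8 2,2-dimethoxyacetaldehyde; 9 methyl acrylate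
Product: 10 methyl 3-hydroxy-4,4-dimethoxy-2-methylidenebutanoate (racemic)
Conditions: DABCO (0.5 equiv), 1,4-dioxane–H2O, 23 °C
Reagents that add atoms: none
Why: Morita–Baylis–Hillman reaction of a reactive α-alkoxy aldehyde with methyl acrylate; the racemic carbinol does not matter because that carbon becomes sp2 in step 6.

Step 6
Reactants: 10 methyl 3-hydroxy-4,4-dimethoxy-2-methylidenebutanoate (racemic)
Product: 12 methyl (2Z)-2-(bromomethyl)-4-oxobut-2-enoate, via dimethyl acetal bromide 11 (not isolated)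
Conditions: 48% aq HBr, conc. H2SO4 (cat.), CH2Cl2, 0 to 23 °C
Reagents that add atoms: hydrogen bromide Br; water O
Why: Acid-mediated SN2' bromination of the Baylis–Hillman alcohol gives the thermodynamic (Z)-2-(bromomethyl)enoate (allylic transposition), and the same aqueous acid hydrolyses the dimethyl acetal to the aldehyde.

Step 7
Reactants: 7 (3R,6Z)-3-hydroxy-3,6-dimethyl-2-oxo-8-[(triethylsilyl)oxy]oct-6-en-4-yn-1-yl acetate; 12 methyl (2Z)-2-(bromomethyl)-4-oxobut-2-enoate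
Product: 13 methyl (2Z,4S,5R,7R,10Z)-5-(acetyloxy)-2-(bromomethyl)-4,7-dihydroxy-7,10-dimethyl-6-oxo-12-[(triethylsilyl)oxy]dodeca-2,10-dien-8-ynoate
Conditions: the appropriate enantiomer of Ipc2BOTf (2.3 equiv), i-Pr2NEt (3 equiv), CH2Cl2, −78 °C; then 12, −78 to −25 °C; pH 7 buffer–MeOH
Reagents that add atoms: none
Why: Reagent-controlled syn boron aldol (Paterson-type, Zimmerman–Traxler chair) of the (Z)-enol borinate formed on the only enolisable side of the ketone, with Re-face attack on the enal setting 8S and 9R while the tertiary hydroxyl is carried as its borinate.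

Step 8
Reactants: 13 methyl (2Z,4S,5R,7R,10Z)-5-(acetyloxy)-2-(bromomethyl)-4,7-dihydroxy-7,10-dimethyl-6-oxo-12-[(triethylsilyl)oxy]dodeca-2,10-dien-8-ynoate
Product: 14 methyl (2Z,4S,5R,7R,10Z)-5-(acetyloxy)-2-(bromomethyl)-7-hydroxy-7,10-dimethyl-4-[(3-methylbutanoyl)oxy]-6-oxo-12-[(triethylsilyl)oxy]dodeca-2,10-dien-8-ynoate
Conditions: isovaleryl chloride, 2,4,6-collidine, CH2Cl2, −20 to 0 °C
Reagents that add atoms: 3-methylbutanoyl chloride CC(C)CC(Cl)=O
Why: Selective O-acylation of the only secondary alcohol (the tertiary propargylic hydroxyl does not react) with a hindered base that spares the allylic bromide, fixing the C8 isovalerate.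

Step 9
Reactants: 14 methyl (2Z,4S,5R,7R,10Z)-5-(acetyloxy)-2-(bromomethyl)-7-hydroxy-7,10-dimethyl-4-[(3-methylbutanoyl)oxy]-6-oxo-12-[(triethylsilyl)oxy]dodeca-2,10-dien-8-ynoate
Product: 15 methyl (2Z,4S,5R,7R,10Z)-5-(acetyloxy)-2-(bromomethyl)-7-hydroxy-7,10-dimethyl-4-[(3-methylbutanoyl)oxy]-6,12-dioxododeca-2,10-dien-8-ynoate
Conditions: (COCl)2, DMSO, CH2Cl2, −78 to −40 °C; then i-Pr2NEt, −78 to 0 °C
Reagents that add atoms: none
Why: Swern oxidation applied directly to the primary triethylsilyl ether (chloride-assisted desilylation to the alkoxysulfonium, then ylide fragmentation) gives the (Z)-enal in one operation without affecting the tertiary alcohol, the esters or the allylic bromide.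

Step 10
Reactants: 15 methyl (2Z,4S,5R,7R,10Z)-5-(acetyloxy)-2-(bromomethyl)-7-hydroxy-7,10-dimethyl-4-[(3-methylbutanoyl)oxy]-6,12-dioxododeca-2,10-dien-8-ynoate
Product: 17 (3aS,4S,5R,7R,10Z,11aR)-5-(acetyloxy)-7-hydroxy-7,10-dimethyl-3-methylidene-2,6-dioxo-2,3,3a,4,5,6,7,11a-octahydro-8,9-didehydrocyclodeca[b]furan-4-yl 3-methylbutanoate, via seco hydroxy ester 16 (not isolated)
Conditions: In powder (2 equiv), THF–H2O 3:1, 0.002 M, 25 °C; then PPTS (cat.), CH2Cl2, 25 °C
Reagents that add atoms: none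
Why: Intramolecular Barbier allylation in which the allylindium from the 2-(bromomethyl)enoate adds through C7 (SE2') to the C6 aldehyde in a chair-like transition state, closing the ten-membered ring pre-organised by the rigid (Z)-enyne, after which the C6 alkoxide lactonises; ring constraints and the C8 stereocentre are expected to give the 6R,7S trans-fused lactone.

Step 11
Reactants: 17 (3aS,4S,5R,7R,10Z,11aR)-5-(acetyloxy)-7-hydroxy-7,10-dimethyl-3-methylidene-2,6-dioxo-2,3,3a,4,5,6,7,11a-octahydro-8,9-didehydrocyclodeca[b]furan-4-yl 3-methylbutanoate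
Product: 18 (4Z,6R,7S,8S,9R,10R)-9-acetoxy-8-(3-methylbutanoyloxy)-1-oxo-3,10-epoxygermacra-2,4,11(13)-trien-12,6-olide (CNP0255553.1)
Conditions: AuCl3 (5 mol %), CH2Cl2, 35 °C
Reagents that add atoms: none
Why: Proposed new method: a transannular, chirality-transferring variant of the gold-catalysed heterocyclization/1,2-migration of 2-hydroxy-2-alkynyl ketones, in which AuCl3 activates the ring alkyne, the C10 ketone oxygen adds 5-endo to C3 to give a bicyclic oxocarbenium vinyl-gold species, the C1 methyl group shifts suprafacially to the cationic C10 while C1 becomes the ketone (semipinacol-type 1,2-shift), and protodeauration releases the 3(2H)-furanone and the C3–O–C10 bridge, the 10R centre arising from 1R because the methyl stays on its own ring face; the closest known reaction is the AuCl3- or PtCl2-catalysed conversion of acyclic and monocyclic 2-hydroxy-2-alkynyl ketones into 3(2H)-furanones, which has not been run across a medium ring or used to relay a stereocentre.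

**Compound list**
1 | (2Z)-3-methylpent-2-en-4-yn-1-ol | OC/C=C(/C)C#C | starting material
2 | triethyl{[(2Z)-3-methylpent-2-en-4-yn-1-yl]oxy}silane | CC[Si](CC)(CC)OC/C=C(/C)C#C | intermediate
3 | methyl pyruvate | CC(=O)C(=O)OC | starting material
4 | methyl (2R,5Z)-2-hydroxy-2,5-dimethyl-7-[(triethylsilyl)oxy]hept-5-en-3-ynoate | CC[Si](CC)(CC)OC/C=C(/C)C#C[C@@](C)(O)C(=O)OC | intermediate
5 | chloroiodomethane | ClCI | starting material
6 | (3R,6Z)-1-chloro-3-hydroxy-3,6-dimethyl-8-[(triethylsilyl)oxy]oct-6-en-4-yn-2-one | CC[Si](CC)(CC)OC/C=C(/C)C#C[C@@](C)(O)C(=O)CCl | intermediate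
7 | (3R,6Z)-3-hydroxy-3,6-dimethyl-2-oxo-8-[(triethylsilyl)oxy]oct-6-en-4-yn-1-yl acetate | CC[Si](CC)(CC)OC/C=C(/C)C#C[C@@](C)(O)C(=O)COC(C)=O | intermediate
8 | 2,2-dimethoxyacetaldehyde | COC(OC)C=O | starting material
9 | methyl acrylate | C=CC(=O)OC | starting material
10 | methyl 3-hydroxy-4,4-dimethoxy-2-methylidenebutanoate (racemic) | C=C(C(=O)OC)C(O)C(OC)OC | intermediate
11 | methyl (2Z)-2-(bromomethyl)-4,4-dimethoxybut-2-enoate (not isolated) | COC(OC)/C=C(\CBr)C(=O)OC | intermediate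
12 | methyl (2Z)-2-(bromomethyl)-4-oxobut-2-enoate | O=C/C=C(\CBr)C(=O)OC | intermediate
13 | methyl (2Z,4S,5R,7R,10Z)-5-(acetyloxy)-2-(bromomethyl)-4,7-dihydroxy-7,10-dimethyl-6-oxo-12-[(triethylsilyl)oxy]dodeca-2,10-dien-8-ynoate | CC[Si](CC)(CC)OC/C=C(/C)C#C[C@@](C)(O)C(=O)[C@H](OC(C)=O)[C@@H](O)/C=C(\CBr)C(=O)OC | intermediate
14 | methyl (2Z,4S,5R,7R,10Z)-5-(acetyloxy)-2-(bromomethyl)-7-hydroxy-7,10-dimethyl-4-[(3-methylbutanoyl)oxy]-6-oxo-12-[(triethylsilyl)oxy]dodeca-2,10-dien-8-ynoate | CC[Si](CC)(CC)OC/C=C(/C)C#C[C@@](C)(O)C(=O)[C@H](OC(C)=O)[C@@H](OC(=O)CC(C)C)/C=C(\CBr)C(=O)OC | intermediate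
15 | methyl (2Z,4S,5R,7R,10Z)-5-(acetyloxy)-2-(bromomethyl)-7-hydroxy-7,10-dimethyl-4-[(3-methylbutanoyl)oxy]-6,12-dioxododeca-2,10-dien-8-ynoate | O=C/C=C(/C)C#C[C@@](C)(O)C(=O)[C@H](OC(C)=O)[C@@H](OC(=O)CC(C)C)/C=C(\CBr)C(=O)OC | intermediate
16 | methyl 2-[(1S,2R,3Z,7R,9R,10S)-9-(acetyloxy)-2,7-dihydroxy-4,7-dimethyl-10-[(3-methylbutanoyl)oxy]-8-oxocyclodec-3-en-5-yn-1-yl]prop-2-enoate (not isolated) | O[C@@H]1/C=C(/C)C#C[C@@](C)(O)C(=O)[C@H](OC(C)=O)[C@@H](OC(=O)CC(C)C)[C@H]1C(=C)C(=O)OC | intermediate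
17 | (3aS,4S,5R,7R,10Z,11aR)-5-(acetyloxy)-7-hydroxy-7,10-dimethyl-3-methylidene-2,6-dioxo-2,3,3a,4,5,6,7,11a-octahydro-8,9-didehydrocyclodeca[b]furan-4-yl 3-methylbutanoate | C=C1C(=O)O[C@@H]2/C=C(/C)C#C[C@@](C)(O)C(=O)[C@H](OC(C)=O)[C@@H](OC(=O)CC(C)C)[C@@H]12 | intermediate
18 | (4Z,6R,7S,8S,9R,10R)-9-acetoxy-8-(3-methylbutanoyloxy)-1-oxo-3,10-epoxygermacra-2,4,11(13)-trien-12,6-olide (CNP0255553.1) | C=C1C(=O)O[C@@H]2/C=C(/C)C3=CC(=O)[C@](C)(O3)[C@H](OC(C)=O)[C@@H](OC(=O)CC(C)C)[C@@H]12 | target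

**Step count and risks**

Total steps: 11 (steps 5 and 6 make the side fragment 12). Longest linear sequence: 9 steps (1 → 2 → 4 → 6 → 7 → 13 → 14 → 15 → 17 → 18).

The three steps most likely to fail:

The aldol of step 7. The (Z)-enolisation of an α-acetoxy ketone, the level of reagent control next to a borylated tertiary carbinol, and acetyl migration in the aldol product are all uncertain. The fallback replaces the stoichiometric boron aldol by a catalytic direct aldol of a free hydroxy ketone and builds the two esters one after the other. It sets out from 7: K2CO3 in MeOH at 0 °C removes the acetate to give (3R,6Z)-1,3-dihydroxy-3,6-dimethyl-8-[(triethylsilyl)oxy]oct-6-en-4-yn-2-one F1. A dinuclear zinc–ProPhenol catalyst (Et2Zn, ProPhenol, THF, −20 °C) then joins F1 and 12 to the syn-diol methyl (2Z,4S,5R,7R,10Z)-2-(bromomethyl)-4,5,7-trihydroxy-7,10-dimethyl-6-oxo-12-[(triethylsilyl)oxy]dodeca-2,10-dien-8-ynoate F2. The less hindered C8 hydroxyl is isovalerylated (isovaleryl chloride, collidine, −40 °C) to the mono-ester methyl (2Z,4S,5R,7R,10Z)-2-(bromomethyl)-5,7-dihydroxy-7,10-dimethyl-4-[(3-methylbutanoyl)oxy]-6-oxo-12-[(triethylsilyl)oxy]dodeca-2,10-dien-8-ynoate F3. Acetylation of the C9 hydroxyl (AcCl, collidine, 0 °C) brings the route back at 14.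

The macrocyclization of step 10. The ten-membered ring closure competes with oligomerisation, and the 6R,7S outcome rests on substrate control. The fallback closes the ring at C8–C9 by aldol after an intermolecular lactone-forming allylation. It sets out from 7 and from 11, the latter now isolated from 10 with NBS–Me2S in CH2Cl2. The Swern conditions of step 9 turn 7 into the enal (3R,6Z)-3-hydroxy-3,6-dimethyl-2,8-dioxooct-6-en-4-yn-1-yl acetate F4. Indium-mediated coupling of F4 with 11 (THF–H2O) gives the hydroxy ester methyl (3S,4R,5Z,9R)-11-(acetyloxy)-3-(dimethoxymethyl)-4,9-dihydroxy-6,9-dimethyl-2-methylidene-10-oxoundec-5-en-7-ynoate F5. PPTS lactonises it to the trans-lactone acetal (3R,6Z)-7-[(2R,3S)-3-(dimethoxymethyl)-4-methylidene-5-oxooxolan-2-yl]-3-hydroxy-3,6-dimethyl-2-oxohept-6-en-4-yn-1-yl acetate F6; the unwanted C6/C7 diastereomers are separated here, since this intermolecular step has no control relative to C1. Aqueous TFA frees the aldehyde (3R,6Z)-7-[(2R,3S)-3-formyl-4-methylidene-5-oxooxolan-2-yl]-3-hydroxy-3,6-dimethyl-2-oxohept-6-en-4-yn-1-yl acetate F7. An intramolecular boron aldol (Bu2BOTf, i-Pr2NEt, CH2Cl2, 0.003 M, −78 °C) closes the ring to the 8-hydroxy macrocycle (3aR,4S,5R,7R,10Z,11aR)-4,7-dihydroxy-7,10-dimethyl-3-methylidene-2,6-dioxo-2,3,3a,4,5,6,7,11a-octahydro-8,9-didehydrocyclodeca[b]furan-5-yl acetate F8. Isovalerylation as in step 8 brings the route back at 17.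

The new transannular cyclization with 1,2-shift of step 11. The ring may hold the C10 carbonyl away from the alkyne, the methyl shift may be slow, or the strained bicycle may not form. The fallback uses known chemistry: the established AuCl3 (or PtCl2) reaction of acyclic 2-hydroxy-2-alkynyl ketones, run before the macrocycle is made. It sets out from 14: AuCl3 (5 mol %) in CH2Cl2 at 35 °C gives the acyclic furanone methyl (2Z,4S,5R)-5-(acetyloxy)-2-(bromomethyl)-5-[(2R)-2-methyl-3-oxo-5-{(2Z)-4-[(triethylsilyl)oxy]but-2-en-2-yl}-2,3-dihydrofuran-2-yl]-4-[(3-methylbutanoyl)oxy]pent-2-enoate F9. The Swern conditions of step 9 give the enal methyl (2Z,4S,5R)-5-(acetyloxy)-2-(bromomethyl)-5-{(2R)-2-methyl-3-oxo-5-[(2Z)-4-oxobut-2-en-2-yl]-2,3-dihydrofuran-2-yl}-4-[(3-methylbutanoyl)oxy]pent-2-enoate F10. The indium Barbier conditions of step 10 then close the ten-membered ring onto the rigid furanone to give the C6-hydroxy C12-methyl ester of 18 (lactone opened; 4Z,6R,7S,8S,9R,10R) F11, which lactonises with PPTS and so comes back to the route at 18.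

**Further compounds**
F1 | step 7 | (3R,6Z)-1,3-dihydroxy-3,6-dimethyl-8-[(triethylsilyl)oxy]oct-6-en-4-yn-2-one | CC[Si](CC)(CC)OC/C=C(/C)C#C[C@@](C)(O)C(=O)CO
F2 | step 7 | methyl (2Z,4S,5R,7R,10Z)-2-(bromomethyl)-4,5,7-trihydroxy-7,10-dimethyl-6-oxo-12-[(triethylsilyl)oxy]dodeca-2,10-dien-8-ynoate | CC[Si](CC)(CC)OC/C=C(/C)C#C[C@@](C)(O)C(=O)[C@H](O)[C@@H](O)/C=C(\CBr)C(=O)OC
F3 | step 7 | methyl (2Z,4S,5R,7R,10Z)-2-(bromomethyl)-5,7-dihydroxy-7,10-dimethyl-4-[(3-methylbutanoyl)oxy]-6-oxo-12-[(triethylsilyl)oxy]dodeca-2,10-dien-8-ynoate | CC[Si](CC)(CC)OC/C=C(/C)C#C[C@@](C)(O)C(=O)[C@H](O)[C@@H](OC(=O)CC(C)C)/C=C(\CBr)C(=O)OC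
F4 | step 10 | (3R,6Z)-3-hydroxy-3,6-dimethyl-2,8-dioxooct-6-en-4-yn-1-yl acetate | O=C/C=C(/C)C#C[C@@](C)(O)C(=O)COC(C)=O
F5 | step 10 | methyl (3S,4R,5Z,9R)-11-(acetyloxy)-3-(dimethoxymethyl)-4,9-dihydroxy-6,9-dimethyl-2-methylidene-10-oxoundec-5-en-7-ynoate | O[C@H](/C=C(/C)C#C[C@@](C)(O)C(=O)COC(C)=O)[C@@H](C(OC)OC)C(=C)C(=O)OC
F6 | step 10 | (3R,6Z)-7-[(2R,3S)-3-(dimethoxymethyl)-4-methylidene-5-oxooxolan-2-yl]-3-hydroxy-3,6-dimethyl-2-oxohept-6-en-4-yn-1-yl acetate | C=C1C(=O)O[C@H](/C=C(/C)C#C[C@@](C)(O)C(=O)COC(C)=O)[C@H]1C(OC)OC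
F7 | step 10 | (3R,6Z)-7-[(2R,3S)-3-formyl-4-methylidene-5-oxooxolan-2-yl]-3-hydroxy-3,6-dimethyl-2-oxohept-6-en-4-yn-1-yl acetate | C=C1C(=O)O[C@H](/C=C(/C)C#C[C@@](C)(O)C(=O)COC(C)=O)[C@H]1C=O
F8 | step 10 | (3aR,4S,5R,7R,10Z,11aR)-4,7-dihydroxy-7,10-dimethyl-3-methylidene-2,6-dioxo-2,3,3a,4,5,6,7,11a-octahydro-8,9-didehydrocyclodeca[b]furan-5-yl acetate | C=C1C(=O)O[C@@H]2/C=C(/C)C#C[C@@](C)(O)C(=O)[C@H](OC(C)=O)[C@@H](O)[C@@H]12
F9 | step 11 | methyl (2Z,4S,5R)-5-(acetyloxy)-2-(bromomethyl)-5-[(2R)-2-methyl-3-oxo-5-{(2Z)-4-[(triethylsilyl)oxy]but-2-en-2-yl}-2,3-dihydrofuran-2-yl]-4-[(3-methylbutanoyl)oxy]pent-2-enoate | CC[Si](CC)(CC)OC/C=C(/C)C1=CC(=O)[C@](C)(O1)[C@H](OC(C)=O)[C@@H](OC(=O)CC(C)C)/C=C(\CBr)C(=O)OC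
F10 | step 11 | methyl (2Z,4S,5R)-5-(acetyloxy)-2-(bromomethyl)-5-{(2R)-2-methyl-3-oxo-5-[(2Z)-4-oxobut-2-en-2-yl]-2,3-dihydrofuran-2-yl}-4-[(3-methylbutanoyl)oxy]pent-2-enoate | O=C/C=C(/C)C1=CC(=O)[C@](C)(O1)[C@H](OC(C)=O)[C@@H](OC(=O)CC(C)C)/C=C(\CBr)C(=O)OC
F11 | step 11 | C6-hydroxy C12-methyl ester of 18 (lactone opened; 4Z,6R,7S,8S,9R,10R) | O[C@@H]1/C=C(/C)C2=CC(=O)[C@](C)(O2)[C@H](OC(C)=O)[C@@H](OC(=O)CC(C)C)[C@H]1C(=C)C(=O)OC
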